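**Plan**

- Retrosynthesis (carotenoid numbering, primed locants for the ε half): C11=C12 is cut (Wittig) into the C15 epoxy dienal 20 and the C25 phosphonium salt 33; 33 is cut at C11'=C12' into trienedial 28 and the ε-ring C15 phosphonium salt 27, which comes from (R)-α-ionone (C9'–C10' by vinyl addition).
- 20 is cut at the C3–O ester bond (Mitsunobu, inversion), at C7=C8 (Horner–Wadsworth–Emmons) and at the two oxirane C–O bonds; C6–C7 comes from carbonylation of an enol triflate made from ketoisophorone.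
- Forward: ketoisophorone → 4S hydroxy ketone → enol triflate → ester → C7 silyl ether with free C3 hydroxyl (9) → hydroxyl-directed epoxidation closes the oxirane, the only ring made → C5 chain extension → palmitoylation with inversion → union with the ε half in the last step.
- Enabling feature: the C5–C6 oxirane is fused to the six-membered ring that carries the C3 oxygen, and C3 is homoallylic to the C5=C6 alkene. The oxirane oxygen lies anti to O3, whereas delivery from a C3 hydroxyl is syn, so the C3 epimer is epoxidised and C3 is inverted afterwards.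
- Stereochemistry: C3 from enzymatic ketone reduction (inverted in step 15), C5 and C6 from syn delivery in step 8, C6' from (R)-α-ionone, C3' from face-selective hydride reduction (step 18), alkene geometry from stabilised olefinations and thermal Z to E equilibration.

Key step: step 8

Assumption: (R)-α-ionone 21 of high enantiomeric purity and a ketoreductase panel are taken as commercial; the tertiary carbinol centre of 26 is an unassigned mixture that is destroyed in step 21.

**Route**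

Step 1
Reactants: 1 ketoisophorone (2,6,6-trimethylcyclohex-2-ene-1,4-dione)
Product: 3 (4S,6R)-4-hydroxy-2,2,6-trimethylcyclohexan-1-one (hydroxyl cis to the C6 methyl), via (6R)-levodione 2 (not isolated)
Conditions: old yellow enzyme 2 (ene-reductase), NADP+ (cat.), D-glucose, glucose dehydrogenase, phosphate buffer pH 7, 30 °C; then 4S-selective NADPH-dependent ketoreductase in the same vessel
Reagents that add atoms: none
Why: Biocatalytic C=C then C=O reduction cascade: the ene-reductase hydrogenates the enedione alkene and sets the methyl-bearing carbon as R, and the ketoreductase then reduces only the unhindered C4 carbonyl, its active site fixing the 4S alcohol.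

Step 2
Reactants: 3 (4S,6R)-4-hydroxy-2,2,6-trimethylcyclohexan-1-one
Product: 4 (4S,6R)-4-[(tert-butyldimethylsilyl)oxy]-2,2,6-trimethylcyclohexan-1-one
Conditions: t-BuMe2SiCl, imidazole, DMF, rt
Reagents that add atoms: tert-butyldimethylsilyl chloride, CC(C)(C)[Si](C)(C)Cl
Why: Imidazole-promoted silylation of a secondary alcohol, which touches no stereocentre.

Step 3
Reactants: 4 (4S,6R)-4-[(tert-butyldimethylsilyl)oxy]-2,2,6-trimethylcyclohexan-1-one
Product: 5 (4S)-4-[(tert-butyldimethylsilyl)oxy]-2,6,6-trimethylcyclohex-1-en-1-yl trifluoromethanesulfonate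
Conditions: LiN(iPr)2, THF, −78 °C; then PhNTf2, −78 → 0 °C; aq. NH4Cl
Reagents that add atoms: N-phenylbis(trifluoromethanesulfonimide), O=S(=O)(N(c1ccccc1)S(=O)(=O)C(F)(F)F)C(F)(F)F
Why: Enolate trapping as the enol triflate: the ketone has a single α-hydrogen (C6), so only one enolate can form, and its O-sulfonylation erases the C6 centre while C4 is untouched.

Step 4
Reactants: 5 (4S)-4-[(tert-butyldimethylsilyl)oxy]-2,6,6-trimethylcyclohex-1-en-1-yl trifluoromethanesulfonate
Product: 6 methyl (4S)-4-[(tert-butyldimethylsilyl)oxy]-2,6,6-trimethylcyclohex-1-ene-1-carboxylate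
Conditions: Pd(OAc)2 (5 mol %), PPh3, CO (1 atm), MeOH, Et3N, DMF, 60 °C
Reagents that add atoms: carbon monoxide, [C-]#[O+]; methanol, CO
Why: Palladium-catalysed methoxycarbonylation of an enol triflate: oxidative addition to zerovalent palladium formed in situ, CO insertion and methanolysis of the acylpalladium install the future C7 carbon.

Step 5
Reactants: 6 methyl (4S)-4-[(tert-butyldimethylsilyl)oxy]-2,6,6-trimethylcyclohex-1-ene-1-carboxylate
Product: 7 [(4S)-4-[(tert-butyldimethylsilyl)oxy]-2,6,6-trimethylcyclohex-1-en-1-yl]methanol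
Conditions: iBu2AlH, CH2Cl2, −78 → 0 °C; aq. KNaC4H4O6
Reagents that add atoms: none
Why: Hydride reduction of an α,β-unsaturated ester to the allylic alcohol, to which the silyl ether is inert.

Step 6
Reactants: 7 [(4S)-4-[(tert-butyldimethylsilyl)oxy]-2,6,6-trimethylcyclohex-1-en-1-yl]methanol
Product: 8 tert-butyl({(4S)-4-[(tert-butyldimethylsilyl)oxy]-2,6,6-trimethylcyclohex-1-en-1-yl}methoxy)diphenylsilane
Conditions: t-BuPh2SiCl, imidazole, DMF, 0 °C → rt
Reagents that add atoms: tert-butyl(chloro)diphenylsilane, CC(C)(C)[Si](Cl)(c1ccccc1)c1ccccc1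
Why: Silylation of the primary allylic alcohol gives a C7 ether that is much more acid-stable than the secondary tert-butyldimethylsilyl ether.

Step 7
Reactants: 8 tert-butyl({(4S)-4-[(tert-butyldimethylsilyl)oxy]-2,6,6-trimethylcyclohex-1-en-1-yl}methoxy)diphenylsilane
Product: 9 (1S)-4-{[(tert-butyldiphenylsilyl)oxy]methyl}-3,5,5-trimethylcyclohex-3-en-1-ol
Conditions: PPTS, EtOH, 50 °C
Reagents that add atoms: none
Why: Acid-catalysed solvolysis should remove the more labile tert-butyldimethylsilyl ether selectively and free the C3 hydroxyl, the bulkier tert-butyldiphenylsilyl ether being far slower to cleave.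

Step 8
Reactants: 9 (1S)-4-{[(tert-butyldiphenylsilyl)oxy]methyl}-3,5,5-trimethylcyclohex-3-en-1-ol; 10 tert-butyl hydroperoxide
Product: 11 (1R,3R,6R)-6-{[(tert-butyldiphenylsilyl)oxy]methyl}-1,5,5-trimethyl-7-oxabicyclo[4.1.0]heptan-3-ol (hydroxyl syn to the oxirane oxygen)
Conditions: VO(acac)2 (5 mol %), t-BuOOH (anhydrous, in decane), CH2Cl2, 0 °C → rt
Reagents that add atoms: tert-butyl hydroperoxide (10), CC(C)(C)OO
Why: t-BuOOH oxidises VO(acac)2 to a pentavalent vanadium species that exchanges a ligand for the C3 hydroxyl of 9 and binds the hydroperoxide, and the activated peroxide oxygen is then passed in one concerted step to the C5=C6 alkene lying beneath it, so that both C–O bonds form together. The closest known reaction is the vanadium-catalysed hydroxyl-directed (Sharpless-type) epoxidation of cyclic homoallylic alcohols such as cyclohex-3-en-1-ol, which gives the cis epoxy alcohol. The oxirane, the only ring formed, closes by suprafacial [2+1] oxygen-atom transfer to the alkene, so its fusion to the six-membered ring is necessarily cis. C5 and C6 are both fixed by the face on which the metal is tethered: the C3 alkoxide, pseudoaxial in the reactive half-chair, can reach only the alkene face on its own side, which gives the oxirane configuration of the target with C3 still epimeric. The step needs one alkene face and no undirected background oxidation, and this is secured because the bulky silyl ether at C7 cannot bind vanadium, the free C3 hydroxyl is the only ligating group, and the electron-rich tetrasubstituted alkene reacts at or below room temperature in a non-coordinating solvent. The product is protected against transannular opening because its hydroxyl sits on the same face as the oxirane oxygen and cannot attack C6 from the rear.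

Step 9
Reactants: 11 (1R,3R,6R)-6-{[(tert-butyldiphenylsilyl)oxy]methyl}-1,5,5-trimethyl-7-oxabicyclo[4.1.0]heptan-3-ol
Product: 12 (1R,3R,6R)-6-{[(tert-butyldiphenylsilyl)oxy]methyl}-1,5,5-trimethyl-7-oxabicyclo[4.1.0]heptan-3-yl acetate
Conditions: Ac2O, pyridine, DMAP (cat.), CH2Cl2, rt
Reagents that add atoms: acetic anhydride, CC(=O)OC(C)=O
Why: DMAP-catalysed acetylation masks the C3 hydroxyl so that C7 can be oxidised, the acetate being chosen because the later iBu2AlH step removes it without a separate operation.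

Step 10
Reactants: 12 (1R,3R,6R)-6-{[(tert-butyldiphenylsilyl)oxy]methyl}-1,5,5-trimethyl-7-oxabicyclo[4.1.0]heptan-3-yl acetate
Product: 13 (1R,3R,6R)-6-(hydroxymethyl)-1,5,5-trimethyl-7-oxabicyclo[4.1.0]heptan-3-yl acetate
Conditions: Bu4NF, AcOH, THF, 0 °C → rt
Reagents that add atoms: none
Why: Fluoride-induced desilylation, buffered with acetic acid so that neither the acetate nor the oxirane should be attacked.

Step 11
Reactants: 13 (1R,3R,6R)-6-(hydroxymethyl)-1,5,5-trimethyl-7-oxabicyclo[4.1.0]heptan-3-yl acetate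
Product: 14 (1R,3R,6S)-6-formyl-1,5,5-trimethyl-7-oxabicyclo[4.1.0]heptan-3-yl acetate
Conditions: Pr4N[RuO4] (5 mol %), N-methylmorpholine N-oxide, 4 Å molecular sieves, CH2Cl2, rt
Reagents that add atoms: none
Why: Ley–Griffith oxidation under neutral conditions converts the hindered primary epoxy alcohol to the aldehyde, which has no α-hydrogen and cannot epimerise.

Step 12
Reactants: 14 (1R,3R,6S)-6-formyl-1,5,5-trimethyl-7-oxabicyclo[4.1.0]heptan-3-yl acetate; 15 triethyl 3-methyl-4-phosphonocrotonate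
Product: 16 ethyl (2E,4E)-5-[(1S,4R,6R)-4-(acetyloxy)-2,2,6-trimethyl-7-oxabicyclo[4.1.0]heptan-1-yl]-3-methylpenta-2,4-dienoate
Conditions: 15, LiN(SiMe3)2, THF, −78 → 0 °C; aq. NH4Cl
Reagents that add atoms: triethyl 3-methyl-4-phosphonocrotonate (15), CCOC(=O)/C=C(C)/CP(=O)(OCC)OCC
Why: Horner–Wadsworth–Emmons olefination with the stabilised C5 phosphonate anion should give the 7E alkene and, through equilibration of the allylic anion, mainly the 9E trisubstituted alkene.

Step 13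
Reactants: 16 ethyl (2E,4E)-5-[(1S,4R,6R)-4-(acetyloxy)-2,2,6-trimethyl-7-oxabicyclo[4.1.0]heptan-1-yl]-3-methylpenta-2,4-dienoate
Product: 17 (1R,3R,6S)-6-[(1E,3E)-5-hydroxy-3-methylpenta-1,3-dien-1-yl]-1,5,5-trimethyl-7-oxabicyclo[4.1.0]heptan-3-ol
Conditions: iBu2AlH (excess), CH2Cl2, −78 → −20 °C; aq. KNaC4H4O6
Reagents that add atoms: none
Why: Hydride reduction converts the dienoate to the allylic alcohol and cleaves the acetate in the same operation, the low temperature sparing the vinyl oxirane.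

Step 14
Reactants: 17 (1R,3R,6S)-6-[(1E,3E)-5-hydroxy-3-methylpenta-1,3-dien-1-yl]-1,5,5-trimethyl-7-oxabicyclo[4.1.0]heptan-3-ol
Product: 18 (2E,4E)-5-[(1S,4R,6R)-4-hydroxy-2,2,6-trimethyl-7-oxabicyclo[4.1.0]heptan-1-yl]-3-methylpenta-2,4-dienal
Conditions: MnO2 (activated), CH2Cl2, rt
Reagents that add atoms: none
Why: MnO2 oxidises only the allylic primary alcohol and leaves the saturated C3 carbinol untouched.

Step 15
Reactants: 18 (2E,4E)-5-[(1S,4R,6R)-4-hydroxy-2,2,6-trimethyl-7-oxabicyclo[4.1.0]heptan-1-yl]-3-methylpenta-2,4-dienal; 19 palmitic acid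
Product: 20 (1R,3S,6S)-1,5,5-trimethyl-6-[(1E,3E)-3-methyl-5-oxopenta-1,3-dien-1-yl]-7-oxabicyclo[4.1.0]heptan-3-yl hexadecanoate
Conditions: 19, PPh3, diisopropyl azodicarboxylate, toluene, 0 °C → rt
Reagents that add atoms: palmitic acid (19), CCCCCCCCCCCCCCCC(=O)O
Why: Mitsunobu esterification: the C3 oxygen is activated as an alkoxyphosphonium ion and displaced by palmitate with inversion, which places the ester anti to the oxirane (3S in carotenoid numbering) and installs the palmitoyl group in the same operation.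

Step 16
Reactants: 21 (R)-α-ionone
Product: 22 2-methyl-2-{(E)-2-[(1R)-2,6,6-trimethylcyclohex-2-en-1-yl]ethenyl}-1,3-dioxolane
Conditions: Me3SiOCH2CH2OSiMe3, Me3SiOTf (cat.), CH2Cl2, −78 → −20 °C
Reagents that add atoms: 1,2-bis(trimethylsilyloxy)ethane, C[Si](C)(C)OCCO[Si](C)(C)C
Why: Noyori ketalisation at low temperature protects the C9 ketone without moving either alkene or touching C6.

Step 17
Reactants: 22 2-methyl-2-{(E)-2-[(1R)-2,6,6-trimethylcyclohex-2-en-1-yl]ethenyl}-1,3-dioxolane; 10 tert-butyl hydroperoxide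
Product: 23 (4R)-3,5,5-trimethyl-4-[(E)-2-(2-methyl-1,3-dioxolan-2-yl)ethenyl]cyclohex-2-en-1-one
Conditions: Rh2(cap)4 (1 mol %, cap = caprolactamate), t-BuOOH, K2CO3 (cat.), CH2Cl2, rt
Reagents that add atoms: tert-butyl hydroperoxide (10), CC(C)(C)OO
Why: Dirhodium-catalysed allylic oxidation: the tert-butylperoxyl radical abstracts hydrogen from C3, the only unhindered secondary allylic position, and the mixed peroxide collapses to the enone, C6 keeping its configuration.

Step 18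
Reactants: 23 (4R)-3,5,5-trimethyl-4-[(E)-2-(2-methyl-1,3-dioxolan-2-yl)ethenyl]cyclohex-2-en-1-one
Product: 24 (1R,4R)-3,5,5-trimethyl-4-[(E)-2-(2-methyl-1,3-dioxolan-2-yl)ethenyl]cyclohex-2-en-1-ol
Conditions: LiBH(s-Bu)3, THF, −78 °C; then H2O
Reagents that add atoms: none
Why: 1,2-Reduction of a β,β-disubstituted cyclohexenone by a bulky trialkylborohydride: with the C6 side chain pseudoaxial, the axial C1 methyl shields the opposite face of the carbonyl, so hydride should enter from the side-chain face (equatorial attack) and give the pseudoaxial 3R alcohol trans to the side chain.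

Step 19
Reactants: 24 (1R,4R)-3,5,5-trimethyl-4-[(E)-2-(2-methyl-1,3-dioxolan-2-yl)ethenyl]cyclohex-2-en-1-ol
Product: 25 (3R,6R)-3-hydroxy-α-ionone
Conditions: PPTS, acetone/H2O, rt
Reagents that add atoms: water, O
Why: Mild acid-catalysed ketal hydrolysis frees the methyl ketone under conditions the allylic alcohol tolerates.

Step 20
Reactants: 25 (3R,6R)-3-hydroxy-α-ionone
Product: 26 (1R,4R)-4-[(1E)-3-hydroxy-3-methylpenta-1,4-dien-1-yl]-3,5,5-trimethylcyclohex-2-en-1-ol (both epimers at the tertiary carbinol)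
Conditions: CH2=CHMgBr (3 equiv), THF, −20 → 0 °C; then H2O
Reagents that add atoms: vinylmagnesium bromide, C=C[Mg]Br
Why: 1,2-Addition of a vinyl Grignard reagent to the methyl enone (one equivalent is spent on the hydroxyl proton) gives the tertiary divinyl carbinol, whose new centre is lost in the next step.

Step 21
Reactants: 26 (1R,4R)-4-[(1E)-3-hydroxy-3-methylpenta-1,4-dien-1-yl]-3,5,5-trimethylcyclohex-2-en-1-ol
Product: 27 {(2E,4E)-5-[(1R,4R)-4-hydroxy-2,6,6-trimethylcyclohex-2-en-1-yl]-3-methylpenta-2,4-dien-1-yl}triphenylphosphonium bromide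
Conditions: PPh3·HBr, MeOH, rt
Reagents that add atoms: triphenylphosphine hydrobromide, [Br-].c1ccccc1[PH+](c1ccccc1)c1ccccc1
Why: PPh3·HBr ionises the tertiary bis-allylic alcohol and PPh3 captures the pentadienyl cation at its primary terminus (allylic transposition) to give the 2E,4E phosphonium salt, the secondary ring alcohol ionising far more slowly.

Step 22
Reactants: 27 {(2E,4E)-5-[(1R,4R)-4-hydroxy-2,6,6-trimethylcyclohex-2-en-1-yl]-3-methylpenta-2,4-dien-1-yl}triphenylphosphonium bromide; 28 (2E,4E,6E)-2,7-dimethylocta-2,4,6-trienedial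
Product: 30 (2E,4E,6E,8E,10E,12E)-13-[(1R,4R)-4-hydroxy-2,6,6-trimethylcyclohex-2-en-1-yl]-2,7,11-trimethyltrideca-2,4,6,8,10,12-hexaenal, via (8Z)-isomer of the C25 hydroxy aldehyde 29 (not isolated)
Conditions: 28 (3 equiv), 1,2-epoxybutane, EtOH, reflux
Reagents that add atoms: (2E,4E,6E)-2,7-dimethylocta-2,4,6-trienedial (28), O=C/C(C)=C/C=C/C=C(C)/C=O
Why: Wittig olefination under base-free conditions (bromide opens 1,2-epoxybutane to an alkoxide that forms the ylide); excess dialdehyde should confine reaction to one formyl group, and the hindered Z isomer at the new bond should relax thermally to E at reflux.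

Step 23
Reactants: 30 (2E,4E,6E,8E,10E,12E)-13-[(1R,4R)-4-hydroxy-2,6,6-trimethylcyclohex-2-en-1-yl]-2,7,11-trimethyltrideca-2,4,6,8,10,12-hexaenal; 19 palmitic acid
Product: 31 (1R,4R)-3,5,5-trimethyl-4-[(1E,3E,5E,7E,9E,11E)-3,7,12-trimethyl-13-oxotrideca-1,3,5,7,9,11-hexaen-1-yl]cyclohex-2-en-1-yl hexadecanoate
Conditions: 19, N,N'-dicyclohexylcarbodiimide, DMAP (cat.), CH2Cl2, 0 °C → rt
Reagents that add atoms: palmitic acid (19), CCCCCCCCCCCCCCCC(=O)O
Why: Steglich esterification acylates the allylic alcohol with retention at C3' and without acid that could ionise that position.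

Step 24
Reactants: 31 (1R,4R)-3,5,5-trimethyl-4-[(1E,3E,5E,7E,9E,11E)-3,7,12-trimethyl-13-oxotrideca-1,3,5,7,9,11-hexaen-1-yl]cyclohex-2-en-1-yl hexadecanoate
Product: 32 (1R,4R)-4-[(1E,3E,5E,7E,9E,11E)-13-hydroxy-3,7,12-trimethyltrideca-1,3,5,7,9,11-hexaen-1-yl]-3,5,5-trimethylcyclohex-2-en-1-yl hexadecanoate
Conditions: NaBH4, MeOH/THF, 0 °C
Reagents that add atoms: none
Why: Borohydride reduction of the conjugated aldehyde is much faster than attack on the ester at 0 °C.

Step 25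
Reactants: 32 (1R,4R)-4-[(1E,3E,5E,7E,9E,11E)-13-hydroxy-3,7,12-trimethyltrideca-1,3,5,7,9,11-hexaen-1-yl]-3,5,5-trimethylcyclohex-2-en-1-yl hexadecanoate
Product: 33 {(2E,4E,6E,8E,10E,12E)-13-[(1R,4R)-4-(hexadecanoyloxy)-2,6,6-trimethylcyclohex-2-en-1-yl]-2,7,11-trimethyltrideca-2,4,6,8,10,12-hexaen-1-yl}triphenylphosphonium bromide
Conditions: PPh3·HBr, CH2Cl2/MeOH, 0 °C → rt
Reagents that add atoms: triphenylphosphine hydrobromide, [Br-].c1ccccc1[PH+](c1ccccc1)c1ccccc1
Why: The polyenylic primary alcohol ionises readily with PPh3·HBr and the cation is trapped by PPh3 at the terminal carbon, giving the C25 Wittig salt while the less easily ionised allylic ester should survive.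

Step 26
Reactants: 20 (1R,3S,6S)-1,5,5-trimethyl-6-[(1E,3E)-3-methyl-5-oxopenta-1,3-dien-1-yl]-7-oxabicyclo[4.1.0]heptan-3-yl hexadecanoate; 33 the C25 phosphonium bromide
Product: 35 (all-E)-(3S,5R,6S,3'R,6'R)-5,6-epoxy-5,6-dihydro-β,ε-carotene-3,3'-diyl dihexadecanoate (CNP0344034.1), via (11Z)-isomer of the diester 34 (not isolated)
Conditions: 1,2-epoxybutane (solvent), 60 °C; then heptane, reflux, argon, dark
Reagents that add atoms: none
Why: Wittig olefination of the epoxy dienal with the C25 ylide under acid-scavenging, base-free conditions forms C11=C12 without touching the esters or the oxirane, and heating should convert the sterically strained 11Z isomer into the all-E polyene.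

**Compound list**

1 | ketoisophorone (2,6,6-trimethylcyclohex-2-ene-1,4-dione) | CC1=CC(=O)CC(C)(C)C1=O | starting material
2 | (6R)-levodione ((6R)-2,2,6-trimethylcyclohexane-1,4-dione) | C[C@@H]1CC(=O)CC(C)(C)C1=O | intermediate (not isolated)
3 | (4S,6R)-4-hydroxy-2,2,6-trimethylcyclohexan-1-one | C[C@@H]1C[C@H](O)CC(C)(C)C1=O | intermediate
4 | (4S,6R)-4-[(tert-butyldimethylsilyl)oxy]-2,2,6-trimethylcyclohexan-1-one | C[C@@H]1C[C@H](O[Si](C)(C)C(C)(C)C)CC(C)(C)C1=O | intermediate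
5 | (4S)-4-[(tert-butyldimethylsilyl)oxy]-2,6,6-trimethylcyclohex-1-en-1-yl trifluoromethanesulfonate | CC1=C(OS(=O)(=O)C(F)(F)F)C(C)(C)C[C@@H](O[Si](C)(C)C(C)(C)C)C1 | intermediate
6 | methyl (4S)-4-[(tert-butyldimethylsilyl)oxy]-2,6,6-trimethylcyclohex-1-ene-1-carboxylate | CC1=C(C(=O)OC)C(C)(C)C[C@@H](O[Si](C)(C)C(C)(C)C)C1 | intermediate
7 | [(4S)-4-[(tert-butyldimethylsilyl)oxy]-2,6,6-trimethylcyclohex-1-en-1-yl]methanol | CC1=C(CO)C(C)(C)C[C@@H](O[Si](C)(C)C(C)(C)C)C1 | intermediate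
8 | tert-butyl({(4S)-4-[(tert-butyldimethylsilyl)oxy]-2,6,6-trimethylcyclohex-1-en-1-yl}methoxy)diphenylsilane | CC1=C(CO[Si](c2ccccc2)(c2ccccc2)C(C)(C)C)C(C)(C)C[C@@H](O[Si](C)(C)C(C)(C)C)C1 | intermediate
9 | (1S)-4-{[(tert-butyldiphenylsilyl)oxy]methyl}-3,5,5-trimethylcyclohex-3-en-1-ol | O[C@@H]1CC(C)(C)C(CO[Si](c2ccccc2)(c2ccccc2)C(C)(C)C)=C(C)C1 | intermediate (key-step precursor)
10 | tert-butyl hydroperoxide | CC(C)(C)OO | starting material
11 | (1R,3R,6R)-6-{[(tert-butyldiphenylsilyl)oxy]methyl}-1,5,5-trimethyl-7-oxabicyclo[4.1.0]heptan-3-ol | O[C@@H]1CC(C)(C)[C@]2(CO[Si](c3ccccc3)(c3ccccc3)C(C)(C)C)O[C@]2(C)C1 | intermediate (key-step product)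
12 | (1R,3R,6R)-6-{[(tert-butyldiphenylsilyl)oxy]methyl}-1,5,5-trimethyl-7-oxabicyclo[4.1.0]heptan-3-yl acetate | CC(=O)O[C@@H]1CC(C)(C)[C@]2(CO[Si](c3ccccc3)(c3ccccc3)C(C)(C)C)O[C@]2(C)C1 | intermediate
13 | (1R,3R,6R)-6-(hydroxymethyl)-1,5,5-trimethyl-7-oxabicyclo[4.1.0]heptan-3-yl acetate | CC(=O)O[C@@H]1CC(C)(C)[C@]2(CO)O[C@]2(C)C1 | intermediate
14 | (1R,3R,6S)-6-formyl-1,5,5-trimethyl-7-oxabicyclo[4.1.0]heptan-3-yl acetate | CC(=O)O[C@@H]1CC(C)(C)[C@]2(C=O)O[C@]2(C)C1 | intermediate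
15 | triethyl 3-methyl-4-phosphonocrotonate (ethyl (2E)-4-(diethoxyphosphoryl)-3-methylbut-2-enoate) | CCOC(=O)/C=C(C)/CP(=O)(OCC)OCC | starting material
16 | ethyl (2E,4E)-5-[(1S,4R,6R)-4-(acetyloxy)-2,2,6-trimethyl-7-oxabicyclo[4.1.0]heptan-1-yl]-3-methylpenta-2,4-dienoate | CC(=O)O[C@@H]1CC(C)(C)[C@]2(/C=C/C(C)=C/C(=O)OCC)O[C@]2(C)C1 | intermediate
17 | (1R,3R,6S)-6-[(1E,3E)-5-hydroxy-3-methylpenta-1,3-dien-1-yl]-1,5,5-trimethyl-7-oxabicyclo[4.1.0]heptan-3-ol | O[C@@H]1CC(C)(C)[C@]2(/C=C/C(C)=C/CO)O[C@]2(C)C1 | intermediate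
18 | (2E,4E)-5-[(1S,4R,6R)-4-hydroxy-2,2,6-trimethyl-7-oxabicyclo[4.1.0]heptan-1-yl]-3-methylpenta-2,4-dienal | O[C@@H]1CC(C)(C)[C@]2(/C=C/C(C)=C/C=O)O[C@]2(C)C1 | intermediate
19 | palmitic acid (hexadecanoic acid) | CCCCCCCCCCCCCCCC(=O)O | starting material
20 | (1R,3S,6S)-1,5,5-trimethyl-6-[(1E,3E)-3-methyl-5-oxopenta-1,3-dien-1-yl]-7-oxabicyclo[4.1.0]heptan-3-yl hexadecanoate | CCCCCCCCCCCCCCCC(=O)O[C@H]1CC(C)(C)[C@]2(/C=C/C(C)=C/C=O)O[C@]2(C)C1 | intermediate
21 | (R)-α-ionone ((3E)-4-[(1R)-2,6,6-trimethylcyclohex-2-en-1-yl]but-3-en-2-one) | CC(=O)/C=C/[C@H]1C(C)=CCCC1(C)C | starting material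
22 | 2-methyl-2-{(E)-2-[(1R)-2,6,6-trimethylcyclohex-2-en-1-yl]ethenyl}-1,3-dioxolane | CC1(OCCO1)/C=C/[C@H]2C(C)=CCCC2(C)C | intermediate
23 | (4R)-3,5,5-trimethyl-4-[(E)-2-(2-methyl-1,3-dioxolan-2-yl)ethenyl]cyclohex-2-en-1-one | CC1(OCCO1)/C=C/[C@H]2C(C)=CC(=O)CC2(C)C | intermediate
24 | (1R,4R)-3,5,5-trimethyl-4-[(E)-2-(2-methyl-1,3-dioxolan-2-yl)ethenyl]cyclohex-2-en-1-ol | CC1(OCCO1)/C=C/[C@H]2C(C)=C[C@H](O)CC2(C)C | intermediate
25 | (3R,6R)-3-hydroxy-α-ionone ((3E)-4-[(1R,4R)-4-hydroxy-2,6,6-trimethylcyclohex-2-en-1-yl]but-3-en-2-one) | CC(=O)/C=C/[C@H]1C(C)=C[C@H](O)CC1(C)C | intermediate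
26 | (1R,4R)-4-[(1E)-3-hydroxy-3-methylpenta-1,4-dien-1-yl]-3,5,5-trimethylcyclohex-2-en-1-ol (both epimers at the tertiary carbinol) | C=CC(C)(O)/C=C/[C@H]1C(C)=C[C@H](O)CC1(C)C | intermediate
27 | {(2E,4E)-5-[(1R,4R)-4-hydroxy-2,6,6-trimethylcyclohex-2-en-1-yl]-3-methylpenta-2,4-dien-1-yl}triphenylphosphonium bromide | [Br-].c1ccccc1[P+](c1ccccc1)(c1ccccc1)C/C=C(C)/C=C/[C@H]1C(C)=C[C@H](O)CC1(C)C | intermediate
28 | (2E,4E,6E)-2,7-dimethylocta-2,4,6-trienedial | O=C/C(C)=C/C=C/C=C(C)/C=O | starting material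
29 | (2E,4E,6E,8Z,10E,12E)-13-[(1R,4R)-4-hydroxy-2,6,6-trimethylcyclohex-2-en-1-yl]-2,7,11-trimethyltrideca-2,4,6,8,10,12-hexaenal | O=C/C(C)=C/C=C/C=C(C)/C=C\C=C(C)\C=C\[C@H]1C(C)=C[C@H](O)CC1(C)C | intermediate (not isolated)
30 | (2E,4E,6E,8E,10E,12E)-13-[(1R,4R)-4-hydroxy-2,6,6-trimethylcyclohex-2-en-1-yl]-2,7,11-trimethyltrideca-2,4,6,8,10,12-hexaenal | O=C/C(C)=C/C=C/C=C(C)/C=C/C=C(C)/C=C/[C@H]1C(C)=C[C@H](O)CC1(C)C | intermediate
31 | (1R,4R)-3,5,5-trimethyl-4-[(1E,3E,5E,7E,9E,11E)-3,7,12-trimethyl-13-oxotrideca-1,3,5,7,9,11-hexaen-1-yl]cyclohex-2-en-1-yl hexadecanoate | O=C/C(C)=C/C=C/C=C(C)/C=C/C=C(C)/C=C/[C@H]1C(C)=C[C@H](OC(=O)CCCCCCCCCCCCCCC)CC1(C)C | intermediate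
32 | (1R,4R)-4-[(1E,3E,5E,7E,9E,11E)-13-hydroxy-3,7,12-trimethyltrideca-1,3,5,7,9,11-hexaen-1-yl]-3,5,5-trimethylcyclohex-2-en-1-yl hexadecanoate | OC/C(C)=C/C=C/C=C(C)/C=C/C=C(C)/C=C/[C@H]1C(C)=C[C@H](OC(=O)CCCCCCCCCCCCCCC)CC1(C)C | intermediate
33 | {(2E,4E,6E,8E,10E,12E)-13-[(1R,4R)-4-(hexadecanoyloxy)-2,6,6-trimethylcyclohex-2-en-1-yl]-2,7,11-trimethyltrideca-2,4,6,8,10,12-hexaen-1-yl}triphenylphosphonium bromide | [Br-].c1ccccc1[P+](c1ccccc1)(c1ccccc1)C/C(C)=C/C=C/C=C(C)/C=C/C=C(C)/C=C/[C@H]1C(C)=C[C@H](OC(=O)CCCCCCCCCCCCCCC)CC1(C)C | intermediate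
34 | (11Z)-(3S,5R,6S,3'R,6'R)-5,6-epoxy-5,6-dihydro-β,ε-carotene-3,3'-diyl dihexadecanoate | CCCCCCCCCCCCCCCC(=O)O[C@H]1CC(C)(C)[C@]2(/C=C/C(C)=C/C=C\C(C)=C\C=C\C=C(C)\C=C\C=C(C)\C=C\[C@H]3C(C)=C[C@H](OC(=O)CCCCCCCCCCCCCCC)CC3(C)C)O[C@]2(C)C1 | intermediate (not isolated)
35 | (all-E)-(3S,5R,6S,3'R,6'R)-5,6-epoxy-5,6-dihydro-β,ε-carotene-3,3'-diyl dihexadecanoate (CNP0344034.1) | CCCCCCCCCCCCCCCC(=O)O[C@H]1CC(C)(C)[C@]2(/C=C/C(C)=C/C=C/C(C)=C/C=C/C=C(C)/C=C/C=C(C)/C=C/[C@H]3C(C)=C[C@H](OC(=O)CCCCCCCCCCCCCCC)CC3(C)C)O[C@]2(C)C1 | target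

**Step count**

Total steps: 26. Longest linear sequence: 16 (steps 1–15, then step 26). The ε branch is 11 steps (16–25, then 26).

**Steps most likely to fail**

1. Step 15 (Mitsunobu palmitoylation). The displacement at C3 must come in axially on the face that carries a C1 methyl, and palmitic acid is a weak acid partner, so elimination to a cyclohexene or simple return of unreacted alcohol may outrun substitution. Fallback: from 18 the Mitsunobu reaction is run with the more acidic 4-nitrobenzoic acid (PPh3, diisopropyl azodicarboxylate, toluene) to give the inverted 4-nitrobenzoate F1. Brief methanolysis (K2CO3, MeOH, 0 °C) frees the 3S hydroxy dienal F2, and carbodiimide esterification with 19 under the conditions of step 23 comes back to the route at 20. Inversion and acylation are thus separated.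

2. Step 8 (directed epoxidation). The vanadium alkoxide has to sit pseudoaxial, syn to a C1 methyl, so binding may be weak; undirected oxidation would then erode facial selectivity, and the Lewis-acidic metal may open the tetrasubstituted oxirane. Fallback: from 7, a Katsuki–Sharpless epoxidation of the primary allylic alcohol (Ti(OiPr)4, D-(−)-diethyl tartrate, t-BuOOH, 4 Å molecular sieves, CH2Cl2, −20 °C) lets the tartrate ligand, not the ring, choose the alkene face and should give the epoxy alcohol F3. Oxidation as in step 11 gives the aldehyde F4, olefination with 15 as in step 12 the dienoate F5, and iBu2AlH reduction the dienol F6. Bu4NF then removes the silyl ether and the route is rejoined at 17.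

3. Step 18 (enone reduction). Hydride may add to the other face of the carbonyl (axial attack) and give mainly the cis alcohol, or basic work-up may epimerise the vinylogous α-position C6. Fallback: from 23, the cis alcohol F7 (formed on purpose with NaBH4 and CeCl3 in MeOH at −78 °C, or taken as it forms in step 18) is inverted by a Mitsunobu reaction with 4-nitrobenzoic acid to the trans ester F8. Methanolysis (K2CO3, MeOH) comes back to the route at 24.

**Further compounds**

F1 | step 15 | (1R,3S,6S)-1,5,5-trimethyl-6-[(1E,3E)-3-methyl-5-oxopenta-1,3-dien-1-yl]-7-oxabicyclo[4.1.0]heptan-3-yl 4-nitrobenzoate | O=C(O[C@H]1CC(C)(C)[C@]2(/C=C/C(C)=C/C=O)O[C@]2(C)C1)c1ccc(cc1)[N+](=O)[O-]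
F2 | step 15 | (2E,4E)-5-[(1S,4S,6R)-4-hydroxy-2,2,6-trimethyl-7-oxabicyclo[4.1.0]heptan-1-yl]-3-methylpenta-2,4-dienal | O[C@H]1CC(C)(C)[C@]2(/C=C/C(C)=C/C=O)O[C@]2(C)C1
F3 | step 8 | [(1R,4R,6R)-4-[(tert-butyldimethylsilyl)oxy]-2,2,6-trimethyl-7-oxabicyclo[4.1.0]heptan-1-yl]methanol | CC(C)(C)[Si](C)(C)O[C@@H]1CC(C)(C)[C@]2(CO)O[C@]2(C)C1
F4 | step 8 | (1S,4R,6R)-4-[(tert-butyldimethylsilyl)oxy]-2,2,6-trimethyl-7-oxabicyclo[4.1.0]heptane-1-carbaldehyde | CC(C)(C)[Si](C)(C)O[C@@H]1CC(C)(C)[C@]2(C=O)O[C@]2(C)C1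
F5 | step 8 | ethyl (2E,4E)-5-[(1S,4R,6R)-4-[(tert-butyldimethylsilyl)oxy]-2,2,6-trimethyl-7-oxabicyclo[4.1.0]heptan-1-yl]-3-methylpenta-2,4-dienoate | CC(C)(C)[Si](C)(C)O[C@@H]1CC(C)(C)[C@]2(/C=C/C(C)=C/C(=O)OCC)O[C@]2(C)C1
F6 | step 8 | (2E,4E)-5-[(1S,4R,6R)-4-[(tert-butyldimethylsilyl)oxy]-2,2,6-trimethyl-7-oxabicyclo[4.1.0]heptan-1-yl]-3-methylpenta-2,4-dien-1-ol | CC(C)(C)[Si](C)(C)O[C@@H]1CC(C)(C)[C@]2(/C=C/C(C)=C/CO)O[C@]2(C)C1
F7 | step 18 | (1S,4R)-3,5,5-trimethyl-4-[(E)-2-(2-methyl-1,3-dioxolan-2-yl)ethenyl]cyclohex-2-en-1-ol | CC1(OCCO1)/C=C/[C@H]2C(C)=C[C@@H](O)CC2(C)C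
F8 | step 18 | (1R,4R)-3,5,5-trimethyl-4-[(E)-2-(2-methyl-1,3-dioxolan-2-yl)ethenyl]cyclohex-2-en-1-yl 4-nitrobenzoate | CC1(OCCO1)/C=C/[C@H]2C(C)=C[C@H](OC(=O)c3ccc(cc3)[N+](=O)[O-])CC2(C)C
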